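**Retrosynthetic overview**
1. Feature: in the cyclohexene (C1 OAc, C2 OH, C3 OH, C4=C5, C6 OBz, C7H2OBz on C5) the C4=C5 bond carries C7 on C5 beside the C6 carbinol. With C7 as an ester this is a ring-embedded α-(hydroxyalkyl)acrylate, a Morita–Baylis–Hillman adduct, flanked by the C3–C2–C1 triol.
2. Late stage: the C1 acetate comes from a C1,C2 cyclic orthoacetate of the triol dibenzoate, both benzoates from the C6,C7 diol, and the diol from the ring ester.
3. Key disconnection C5–C6, the only ring closure (the carbocycle): a phosphine-mediated cyclisation of an enoate aldehyde.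
4. The open chain maps C4, C3, C2, C1, C6 onto C1–C5 of D-arabinose, with C5 and C7 from a stabilised ylide: acetonide on the cis-diol (O1/O2), Wittig on the lactol, silylation, oxidation at C6.

Key step: step 6

Assumption: target ring locants are used throughout, and with C1→C6 drawn clockwise O1 and O2 are up and O3 and O6 are down (target 1S,2S,3R,6S); the lactol is used as its anomeric mixture, and centres that exist only in non-isolated intermediates are left undefined.

**Step 1**
Reactants: 1 D-arabinose
Product: 2 3,4-O-isopropylidene-D-arabinopyranose (anomeric mixture)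
Conditions: Me2C(OMe)2, p-TsOH·H2O (cat.), DMF, rt; then Et3N
Reagents that add atoms: 2,2-dimethoxypropane, COC(C)(C)OC
Why: Acid-catalysed acetal exchange (acetonide formation) under kinetic control in DMF should engage the only cis-diol of the pyranose, sugar O3/O4 (ring O2/O1), leaving the lactol free and touching no stereocentre.

**Step 2**
Reactants: 2 3,4-O-isopropylidene-D-arabinopyranose; 3 methyl (triphenylphosphoranylidene)acetate
Product: 4 methyl (E)-2,3-dideoxy-5,6-O-isopropylidene-D-arabino-hept-2-enonate (diol; the hydroxyls on the future C3 and C6 are free)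
Conditions: 3 (1.3 equiv), PhCO2H (cat.), toluene, 70 °C
Reagents that add atoms: methyl (triphenylphosphoranylidene)acetate (3), COC(=O)C=P(c1ccccc1)(c1ccccc1)c1ccccc1
Why: Wittig olefination of the lactol through its open hydroxy-aldehyde form with a stabilised ylide in a non-polar medium should give the E enoate, adding C5 and C7 and releasing the primary hydroxyl on the future C6.

**Step 3**
Reactants: 4 enoate diol
Product: 5 methyl (E)-4,7-bis-O-(tert-butyldimethylsilyl)-2,3-dideoxy-5,6-O-isopropylidene-D-arabino-hept-2-enonate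
Conditions: TBSOTf (2.5 equiv), 2,6-lutidine, CH2Cl2, −78 to 0 °C
Reagents that add atoms: tert-butyldimethylsilyl trifluoromethanesulfonate, CC(C)(C)[Si](C)(C)OS(=O)(=O)C(F)(F)F
Why: Silyl ether formation with a silyl triflate and a hindered pyridine base caps both hydroxyls without exposing the γ-oxygenated enoate to a nucleophile or strong base, and at low temperature should leave the acetonide alone.

**Step 4**
Reactants: 5 bis-silyl ether
Product: 6 methyl (E)-4-O-(tert-butyldimethylsilyl)-2,3-dideoxy-5,6-O-isopropylidene-D-arabino-hept-2-enonate (primary hydroxyl on the future C6 free)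
Conditions: HF·pyridine, pyridine, THF, 0 °C
Reagents that add atoms: none
Why: Buffered fluoride-mediated desilylation is governed by steric access, so the primary silyl ether should cleave well before the secondary allylic one flanked by the dioxolane, and the acetonide is not hydrolysed.

**Step 5**
Reactants: 6 primary alcohol
Product: 7 methyl (2E,4R)-4-[(tert-butyldimethylsilyl)oxy]-4-[(4R,5S)-5-formyl-2,2-dimethyl-1,3-dioxolan-4-yl]but-2-enoate (enoate aldehyde; CHO is the future C6)
Conditions: TEMPO (cat.), PhI(OAc)2, CH2Cl2, rt; used at once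
Reagents that add atoms: none
Why: Oxoammonium (TEMPO) oxidation with PhI(OAc)2 as terminal oxidant stops at the aldehyde under anhydrous, base-free conditions, so C1 on the cis-dioxolane, now α to the aldehyde, should not epimerise.

**Step 6**
Reactants: 7 enoate aldehyde
Product: 10 methyl 1,2-O-isopropylidene-3-O-TBS-6-hydroxycyclohex-4-ene-5-carboxylate (O1/O2 up; O3/O6 down), via phosphonium enolate 8 (not isolated), via phosphonium aldolate 9 (not isolated)
Conditions: PMe3 (0.5 equiv, 1.0 M in THF), t-AmOH, rt, 0.05 M, argon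
Reagents that add atoms: none
Why: This is an intramolecular Morita–Baylis–Hillman reaction: PMe3 adds reversibly to C4 of the enoate to give β-phosphonio enolate 8, C5 adds to the C6 aldehyde to form the C5–C6 bond (alkoxide 9), and proton transfer from C5 relayed by the tertiary alcohol followed by E1cB loss of PMe3 restores C4=C5 inside the new ring. The closest known reaction type is the trialkylphosphine-mediated cyclisation of ω-formyl α,β-unsaturated esters and thioesters to 2-acylcycloalk-2-enols. The cyclohexene closes in a 6-(enolexo)-exo-trig aldol mode, helped by the cis-fused dioxolane, which holds C6 and the C3 chain gauche across the C1–C2 bond. C6 is the only new stereocentre and is set by the substrate: in the chair-like transition state C2–O and C3–OTBS are equatorial, C1–O is axial, and the aldehyde C=O sits axial, antiperiplanar to the C1–O dipole and clear of allylic 1,3-strain with the exocyclic enolate, which places O6 trans to O1. The step needs this face selectivity and needs C1 not to epimerise; the weakly basic phosphine, the absence of amine base and fast closure onto an electrophilic α-alkoxy aldehyde should secure both. C1, C2 and C3 are carried unchanged from D-arabinose.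

**Step 7**
Reactants: 10 cyclohexenol ester
Product: 11 C6,C7 diol: 1,2-O-isopropylidene-3-O-TBS-5-(hydroxymethyl)cyclohex-4-en-6-ol (O1/O2 up; O3/O6 down)
Conditions: i-Bu2AlH (4 equiv), CH2Cl2, −78 to −40 °C; aq. potassium sodium tartrate
Reagents that add atoms: none
Why: Hydride reduction with i-Bu2AlH reduces the conjugated methyl ester in 1,2-fashion to the primary allylic alcohol (one equivalent is spent on the C6 hydroxyl), leaving the alkene, silyl ether, acetonide and all stereocentres untouched.

**Step 8**
Reactants: 11 C6,C7 diol; 12 benzoyl chloride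
Product: 13 C6,C7 dibenzoate: 1,2-O-isopropylidene-3-O-TBS-6-O-benzoyl-5-(benzoyloxymethyl)cyclohex-4-ene (O1/O2 up; O3/O6 down)
Conditions: BzCl (3 equiv), pyridine, DMAP (cat.), CH2Cl2, 0 °C to rt
Reagents that add atoms: benzoyl chloride (12), O=C(Cl)c1ccccc1
Why: Pyridine/DMAP-catalysed acylation (nucleophilic acyl transfer) with excess acid chloride esterifies both the primary C7 and the secondary allylic C6 hydroxyl, with retention at C6 because only O–acyl bonds form.

**Step 9**
Reactants: 13 dibenzoate
Product: 14 triol dibenzoate: 6-O-benzoyl-5-(benzoyloxymethyl)cyclohex-4-ene-1,2,3-triol (O1/O2 up; O3/O6 down)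
Conditions: CF3CO2H/H2O (4:1), 0 °C to rt; co-evaporation with toluene
Reagents that add atoms: none
Why: Aqueous acid hydrolysis cleaves the isopropylidene acetal and the secondary silyl ether in one operation, while the benzoates are inert to aqueous trifluoroacetic acid and base-promoted acyl migration is not expected.

**Step 10**
Reactants: 14 triol dibenzoate; 15 trimethyl orthoacetate
Product: 17 target (1S,2S,3R,6S)-6-(benzoyloxy)-5-[(benzoyloxy)methyl]-2,3-dihydroxycyclohex-4-en-1-yl acetate, via cyclic orthoacetate 16 (not isolated)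
Conditions: MeC(OMe)3 (1.2 equiv), (+)-10-camphorsulfonic acid (cat.), MeCN, rt; then AcOH/H2O (4:1), rt; no basic work-up
Reagents that add atoms: trimethyl orthoacetate (15), CC(OC)(OC)OC; water, O
Why: Acid-catalysed orthoester exchange closes a 2-methoxy-2-methyl-1,3-dioxolane on the only cis-diol (O1/O2), and mild aqueous acid opening of cyclic orthoesters gives the axial ester kinetically, the axial oxygen being O1 in the half-chair that keeps the C6 benzoate pseudoaxial (avoiding allylic 1,2-strain with the C5 substituent) and O2 and O3 equatorial.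

**Compound list**
1 | D-arabinose | O=C[C@@H](O)[C@H](O)[C@H](O)CO | starting material
2 | 3,4-O-isopropylidene-D-arabinopyranose (anomeric mixture) | OC1OC[C@H]2OC(C)(C)O[C@H]2[C@@H]1O | intermediate
3 | methyl (triphenylphosphoranylidene)acetate | COC(=O)C=P(c1ccccc1)(c1ccccc1)c1ccccc1 | starting material
4 | methyl (E)-2,3-dideoxy-5,6-O-isopropylidene-D-arabino-hept-2-enonate | COC(=O)/C=C/[C@@H](O)[C@@H]1OC(C)(C)O[C@@H]1CO | intermediate
5 | methyl (E)-4,7-bis-O-(tert-butyldimethylsilyl)-2,3-dideoxy-5,6-O-isopropylidene-D-arabino-hept-2-enonate | COC(=O)/C=C/[C@@H](O[Si](C)(C)C(C)(C)C)[C@@H]1OC(C)(C)O[C@@H]1CO[Si](C)(C)C(C)(C)C | intermediate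
6 | methyl (E)-4-O-(tert-butyldimethylsilyl)-2,3-dideoxy-5,6-O-isopropylidene-D-arabino-hept-2-enonate | COC(=O)/C=C/[C@@H](O[Si](C)(C)C(C)(C)C)[C@@H]1OC(C)(C)O[C@@H]1CO | intermediate
7 | methyl (2E,4R)-4-[(tert-butyldimethylsilyl)oxy]-4-[(4R,5S)-5-formyl-2,2-dimethyl-1,3-dioxolan-4-yl]but-2-enoate | COC(=O)/C=C/[C@@H](O[Si](C)(C)C(C)(C)C)[C@@H]1OC(C)(C)O[C@@H]1C=O | intermediate
8 | phosphonium enolate zwitterion (PMe3 on C4, ester enolate at C5; C4 undefined) | COC([O-])=CC([P+](C)(C)C)[C@@H](O[Si](C)(C)C(C)(C)C)[C@@H]1OC(C)(C)O[C@@H]1C=O | intermediate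
9 | phosphonium aldolate zwitterion (ring closed, PMe3 on C4, alkoxide on C6; C4 and C5 undefined) | CC1(C)O[C@H]2[C@@H](O1)[C@H](O[Si](C)(C)C(C)(C)C)C([P+](C)(C)C)C(C(=O)OC)[C@@H]2[O-] | intermediate
10 | methyl 1,2-O-isopropylidene-3-O-TBS-6-hydroxycyclohex-4-ene-5-carboxylate (O1/O2 up; O3/O6 down) | CC1(C)O[C@H]2[C@@H](O1)[C@H](O[Si](C)(C)C(C)(C)C)C=C(C(=O)OC)[C@@H]2O | intermediate
11 | C6,C7 diol (1,2-O-isopropylidene, 3-O-TBS) | CC1(C)O[C@H]2[C@@H](O1)[C@H](O[Si](C)(C)C(C)(C)C)C=C(CO)[C@@H]2O | intermediate
12 | benzoyl chloride | O=C(Cl)c1ccccc1 | starting material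
13 | C6,C7 dibenzoate (1,2-O-isopropylidene, 3-O-TBS) | CC1(C)O[C@H]2[C@@H](O1)[C@H](O[Si](C)(C)C(C)(C)C)C=C(COC(=O)c1ccccc1)[C@@H]2OC(=O)c1ccccc1 | intermediate
14 | triol dibenzoate (C1, C2, C3 hydroxyls free) | O[C@H]1[C@@H](O)[C@H](O)C=C(COC(=O)c2ccccc2)[C@@H]1OC(=O)c1ccccc1 | intermediate
15 | trimethyl orthoacetate | CC(OC)(OC)OC | starting material
16 | C1,C2-O-(1-methoxyethylidene) cyclic orthoacetate of 14 (orthoester carbon undefined) | COC1(C)O[C@H]2[C@@H](O1)[C@H](O)C=C(COC(=O)c1ccccc1)[C@@H]2OC(=O)c1ccccc1 | intermediate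
17 | (1S,2S,3R,6S)-6-(benzoyloxy)-5-[(benzoyloxy)methyl]-2,3-dihydroxycyclohex-4-en-1-yl acetate | CC(=O)O[C@H]1[C@@H](O)[C@H](O)C=C(COC(=O)c2ccccc2)[C@@H]1OC(=O)c1ccccc1 | target

**Step count**
Total: 10 steps. Longest linear sequence: 10 steps from D-arabinose (fully linear).

**Steps most likely to fail**

Step 6. The risk is closure through the other aldehyde face, so that O6 comes out cis to O1 (alone or mixed with 10). The fallback keeps this material and inverts C6 when the benzoate is put on. Setting out from 7, the same PMe3 cyclisation would give the C6 epimer of the cyclohexenol ester F1. Reduction with i-Bu2AlH (CH2Cl2, −78 °C) would give the C6-epimeric C6,C7 diol F2. BzCl (1.05 equiv) with 2,4,6-collidine in CH2Cl2 at −40 °C should benzoylate only the primary hydroxyl to give the C6-epimeric C7 monobenzoate F3. A Mitsunobu reaction (PPh3, DIAD, PhCO2H, toluene, 0 °C to rt) then installs the C6 benzoate by SN2 displacement with inversion, on the face trans to O1, and returns to the route at 13.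

Step 10. The risks are opening of the orthoacetate toward O2, acetylation of the free C3 hydroxyl through a mixed orthoester, and drift of the acetyl group from O1 to O2. The fallback tells the three hydroxyls apart by ring geometry. Setting out from 14, butane-2,3-dione, HC(OMe)3 and BF3·OEt2 (cat.) in MeOH at rt should form a butane-2,3-diacetal only on the trans-diequatorial C2,C3 diol. The cis C1,C2 pair cannot give the trans-fused, doubly anomerically stabilised dioxane, so the product is the C2,C3-O-(2,3-dimethoxybutane-2,3-diyl) acetal with free C1 hydroxyl F4. Ac2O, pyridine and DMAP acetylate the only free hydroxyl to give the C1 acetate of the diacetal F5. CF3CO2H/H2O (9:1) at rt removes the diacetal and returns to the route at 17.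

Step 2. The risks are conjugate addition of the released primary hydroxyl to the new enoate (closure to a tetrahydropyran), and formation of Z olefin that lactonises onto the adjacent hydroxyl. The fallback introduces the acceptor only after both hydroxyls are silylated. Setting out from 2, Wittig methylenation with Ph3P=CH2 (from Ph3PCH3Br and KOt-Bu, 3 equiv; THF, 0 °C to rt) would give the terminal alkene diol 1,2-dideoxy-4,5-O-isopropylidene-D-arabino-hex-1-enitol F6. TBSOTf and 2,6-lutidine would give the bis-TBS ether of the alkene diol F7. Cross-metathesis with methyl acrylate (second-generation Hoveyda–Grubbs catalyst, RuCl2(H2IMes)(=CH-C6H4-2-OiPr), CH2Cl2, 40 °C) should give the E enoate and return to the route at 5.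

**Further compounds**
F1 | step 6 | C6 epimer of the cyclohexenol ester (O6 up, cis to O1) | CC1(C)O[C@H]2[C@@H](O1)[C@H](O[Si](C)(C)C(C)(C)C)C=C(C(=O)OC)[C@H]2O
F2 | step 6 | C6-epimeric C6,C7 diol | CC1(C)O[C@H]2[C@@H](O1)[C@H](O[Si](C)(C)C(C)(C)C)C=C(CO)[C@H]2O
F3 | step 6 | C6-epimeric C7 monobenzoate | CC1(C)O[C@H]2[C@@H](O1)[C@H](O[Si](C)(C)C(C)(C)C)C=C(COC(=O)c1ccccc1)[C@H]2O
F4 | step 10 | C2,C3-O-(2,3-dimethoxybutane-2,3-diyl) acetal with free C1 hydroxyl | O[C@H]1[C@H]2OC(C)(OC)C(C)(OC)O[C@@H]2C=C(COC(=O)c2ccccc2)[C@@H]1OC(=O)c1ccccc1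
F5 | step 10 | C1 acetate of the diacetal | CC(=O)O[C@H]1[C@H]2OC(C)(OC)C(C)(OC)O[C@@H]2C=C(COC(=O)c2ccccc2)[C@@H]1OC(=O)c1ccccc1
F6 | step 2 | 1,2-dideoxy-4,5-O-isopropylidene-D-arabino-hex-1-enitol | C=C[C@@H](O)[C@@H]1OC(C)(C)O[C@@H]1CO
F7 | step 2 | bis-TBS ether of the alkene diol | C=C[C@@H](O[Si](C)(C)C(C)(C)C)[C@@H]1OC(C)(C)O[C@@H]1CO[Si](C)(C)C(C)(C)C
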